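Per second is the unit to think in here: the free monomer runs in at 0.00667 s⁻¹ of its charge each second.

- north: free monomer 2 M (fed, over 2.5 min); transfer agent 0.20 M; initiator 2 mol%; run made earlier; the fed solution adds 1.0 times the starting volume
- flask: free monomer 2.0 M (fed, over 2.5 min); transfer agent 0.200 M; initiator 1 mol%; time 2.5 min; the fed solution adds 1.0 times the starting volume

north run (percent of the free monomer charged)

| time / s | monomer in chains / % | free monomer / % |
|---|---|---|
| 10.0 | 0 | 6.1 |
| 20.0 | 2.1 | 10.6 |
| 25.0 | 4.3 | 11.5 |
| 40.0 | 14.7 | 11.3 |
| 50.0 | 23.1 | 10.2 |

(each reading ± 0.5 percentage points)

- every charge counts on the volume at the start, and the solution that is fed holds the whole dose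
- the average divides the monomer in chains by the number of chains begun, living and dead together
- the numbers in the tables scatter with a standard deviation of 0.5 percentage points
- the earlier runs do not show the number of chains; that part of a forecast is a guess
- percentages count the whole charge, also what has not yet gone in
- no earlier run changes the charge of initiator; that part of a forecast is a guess

* average number of monomer units in a chain (chains begun, living or dead) at 2.5 min
* part of the free monomer that has reacted at 2.5 min

From 40.0 s to 50.0 s the north run put 8.4 percentage points of the charge into chains while free monomer stood between 10.2% and 11.3%. That reads as 0.0781 s⁻¹. Call this the uptake constant, the share of the free monomer present that enters chains per second. It is a pseudo-first-order constant, and you should expect it to follow the concentration of growing ends.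

Now turn the settings one by one. The flask's feed is the same as north's, and so is its starting [transfer agent], so neither moves this reckoning. The initiator drops to half of the north loading. No run tests that change, so I guess the uptake constant follows the loading in proportion, which gives this flask 0.0391 s⁻¹. With feed and uptake in balance, free monomer sits at feed over uptake constant, 17.1%, so I expect 82.9% reacted. If each initiator charged begins one chain, which is also a guess, the average chain holds 82.9 units.

The forecast, counting “0.20 M transfer agent, if nearly all used” towards the chains, says 8 units and 86%, and my reckoning differs on both. The flask gives 79.4 units and 80.5%.

    living end + transfer agent → dead chain (kL = 0.0480 M⁻¹ s⁻¹)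
    initiator + monomer in chains → spent initiator (k = 0.00187 M⁻¹ s⁻¹)
    free monomer + living end → monomer in chains + living end, rate k3*[living end]*[free monomer] (k = 5.18 M⁻¹ s⁻¹)
    free monomer → uncatalysed product (k = 0.00279 s⁻¹)
    free monomer + initiator → living end + monomer in chains (k = 0.0992 M⁻¹ s⁻¹)

In this scheme the uptake constant is the growth constant times [living end]. In the flask that is 0.0400 s⁻¹ at 1.25 min and 0.0268 s⁻¹ at 2.50 min, less than my 0.0391 s⁻¹, when free monomer stands at 19.5%. The neighbour flask holds 0.25 mol% of initiator, its other charges as in the flask, so the same proportion from north gives 0.00977 s⁻¹. Its living ends give 0.00679 s⁻¹ at 2.50 min, which is 0.695 of that reckoning, against 0.686 in the flask at that same time. The neighbour flask ends with 53.0% of its free monomer reacted and an average chain of 164 units.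

The runs are simulated for an exercise; the scatter is artificial.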